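Slowness is the first thing you see in these runs: J climbs for hours at a nearly steady pace, so what you want to know about the flask at 20 h is where that climb stops.

in all of them: Q 0.18 M; X 0.198 M

|  | temperature | remark | time |
|---|---|---|---|
| Wednesday's | 90 °C | the very flask that is asked about, followed so far |  |
| Thursday's | 75 °C | run made earlier |  |
| flask | 90 °C |  | 20 h |

| run | time / h | J / % |
|---|---|---|
| Wednesday's | 1.00 | 6.9 |
| Wednesday's | 1.33 | 10.8 |
| Wednesday's | 2.00 | 17.4 |
| Wednesday's | 3.00 | 28.4 |
| Wednesday's | 5.00 | 45.9 |
| Wednesday's | 8.00 | 64.0 |
| Wednesday's | 12.0 | 72.2 |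
| Thursday's | 2.00 | 6.2 |
| Thursday's | 3.00 | 10.4 |
| Thursday's | 4.00 | 14.1 |
| Thursday's | 6.00 | 22.3 |
| Thursday's | 10.0 | 37.0 |
| Thursday's | 15.0 | 51.5 |
| Thursday's | 25.0 | 66.9 |

(scatter of a reading: 0.3 percentage points)

- epsilon: at 20 h raise the temperature by 10 K, then wait 40 h
- alpha: at 20 h add X, 100 % of the amount charged, then wait 40 h
- theta: at 20 h take out 90 % of the J then present, then wait 40 h
- delta: change nothing and wait 40 h more

- Q is a solid; its amount is given per volume of the solution
- what is taken out of J is counted as made
- the analysis behind the earlier runs scatters by 0.3 percentage points, standard deviation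
- at the start none of Q is in solution
- additions bring no volume worth counting

- J, in percent of the Q first charged, at 20 h
- what to do for the largest gain in J; "none" if nothing gains more than 2 percentage points (epsilon / alpha / theta / delta / none)
- J present, with what was taken out counted in, in percent of the Q first charged, after alpha
- J present, with what was taken out counted in, in percent of the Q first charged, after theta

Write the balance of Q, the limiting reagent by charge, since its 0.18 M is less than the 0.198 M of X, and two extreme flasks can be done in your head. In the first, each X makes one J, so J climbs to 100 % of the Q charged. In the second, suppose X ended at Wednesday's last reading, so J stays at 72.2 % and each J has cost 1.52 X.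

My own reckoning puts the flask between them, because Wednesday's run still gained 8.2 percentage points in its last interval of 4.00 h, but its pace had fallen by a factor of 2.94. If each later interval shrinks by that factor, the tail adds 4.2 points, and J stops near 76.4 %, as a reading. Carry the X bill, the X charged per J if X is what ends the climb at that stop, 1.44, which is more than the 1.10 X charged per Q, so I would choose alpha.

The forecast gives 74 %, lower than my stop, with alpha, 97 % after alpha and 75 % after theta, holding that “A plateau that does not move with temperature argues against equilibrium and points to something used up.”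

The flask gives 78.1 % at 20 h, and the best option is alpha, which gains 7.3 points and ends at 85.4 %, while theta ends at 82.2 %.

    E + X → J (k = 0.0400 M⁻¹ min⁻¹, Ea = 93.0 kJ mol⁻¹)
    Q ⇌ E, rate k2*(cs2 - [E]) while solid is left; crystals form when [E] > cs2 (solubility = 0.0810 M, k = 0.0170 min⁻¹)
    X → Z (k = 4.40 × 10⁻⁴ min⁻¹, Ea = 130 kJ mol⁻¹)
    2 E → D (k = 0.00700 M⁻¹ min⁻¹, Ea = 100 kJ mol⁻¹)
    (constants at 90 °C)

Left to 200 h, this flask holds 82.7 % of J and 0.0186 % of its X, so its bill comes to 1.33, less than my 1.44. At 20.0 h this flask holds 0 % of Q, 14.5 % as D, 7.39 % as E and 11 % of its X, E is used by the step to J at 4.6 times the rate of the step to D, and J plus E comes to 85.5 %, beside 85.4 % after alpha and the forecast's 97 %.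

In the neighbour charged with 0.34 M of X, the bill gives a ceiling of 131 %, past the Q charged, so Q should run out first, leaving 23.8 % of its X. Computed, that neighbour reaches 94.0 % of J at 20.0 h, with 0.31 % of the charged Q still there, solid or dissolved, and 26 % of its X left.

The readings come from a simulation with made-up constants, noise included.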